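**Strategy**

The upper flavan unit is cut across its heterocyclic ring C at O1–C8a and C3–C4. In one copper-mediated operation a ring A benzylic Grignard reagent (C4, with bromine on C8a) is joined to an enantioenriched ring B propargylic alcohol (O1–C2–C3): the magnesium alkoxide on O1 steers the benzyl group onto alkyne carbon C3, and the same oxygen then closes the pyran ring by Ullmann arylation at C8a. The step exploits the 1,3-relationship of O1 and C3 about the stereocentre C2. The surplus alkyne carbon is later excised to a C3 ketone that is reduced cis; C4 is then oxidised and joined to C6 of C8-brominated gallocatechin, followed by galloylation and hydrogenolysis.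

Key step: step 5

Remark: the target is read as (−)-epigallocatechin 3-O-gallate-(4β→6)-(+)-gallocatechin (upper unit 2R,3R,4S; lower unit 2R,3S); compounds 1, 6, 17 and 22 are taken as commercial.

**Route**

Step 1
Reactants: 1 1,3-bis(benzyloxy)-5-bromobenzene
Product: 3 2-bromo-4,6-bis(benzyloxy)benzaldehyde, via iminium salt 2 (not isolated)
Conditions: POCl3, DMF, 0 → 70 °C; then aq NaOAc
Reagents that add atoms: N,N-dimethylformamide, CN(C)C=O; water, O
Why: Vilsmeier–Haack formylation should go to the ring carbon that is para to one benzyloxy group, ortho to the other and next to bromine, which is less hindered than the position between the two benzyloxy groups; the minor regioisomer is removed by crystallisation and no stereocentre is formed.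

Step 2
Reactants: 3 2-bromo-4,6-bis(benzyloxy)benzaldehyde
Product: 4 [2-bromo-4,6-bis(benzyloxy)phenyl]methanol
Conditions: NaBH4, THF/MeOH, 0 °C
Reagents that add atoms: none
Why: Borohydride reduction of the aryl aldehyde gives the benzylic alcohol and leaves the aryl bromide and the benzyl ethers untouched; no stereocentre is formed.

Step 3
Reactants: 4 [2-bromo-4,6-bis(benzyloxy)phenyl]methanol
Product: 5 1,5-bis(benzyloxy)-3-bromo-2-(chloromethyl)benzene
Conditions: SOCl2, DMF (cat.), CH2Cl2, 0 °C; used crude
Reagents that add atoms: thionyl chloride, O=S(Cl)Cl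
Why: Chlorodehydroxylation of the electron-rich benzylic alcohol with SOCl2 gives the chloride, chosen over the bromide because it should form the benzylic Grignard reagent with less Wurtz coupling.

Step 4
Reactants: 6 3,4,5-tris(benzyloxy)benzaldehyde
Product: 8 (S)-1-[3,4,5-tris(benzyloxy)phenyl]prop-2-yn-1-ol, via silylalkyne carbinol 7 (not isolated)
Conditions: Me2Zn, (S,S)-ProPhenol (10 mol %), Ph3P=O (20 mol %), trimethylsilylacetylene, toluene, 4 °C; then K2CO3, MeOH, rt (same flask)
Reagents that add atoms: trimethylsilylacetylene, C#C[Si](C)(C)C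
Why: Zinc/ProPhenol-catalysed enantioselective alkynylation of the aromatic aldehyde sets the future C2 stereocentre by facial selection in the chiral dinuclear zinc pocket (the ligand antipode is the one that gives the (S)-ethynyl carbinol, to be confirmed on the first run), and mild methanolysis then removes the C-silyl group.

Step 5
Reactants: 5 1,5-bis(benzyloxy)-3-bromo-2-(chloromethyl)benzene, 8 (S)-1-[3,4,5-tris(benzyloxy)phenyl]prop-2-yn-1-ol
Product: 13 (2S)-5,7-bis(benzyloxy)-3-methylidene-2-[3,4,5-tris(benzyloxy)phenyl]chromane, via benzylmagnesium chloride 9 (not isolated), via chloromagnesium alkoxide 10 (not isolated), via vinylmagnesium chelate 11 (not isolated), via bromo allylic alcohol 12 (not isolated)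
Conditions: 5, Mg, Et2O, 0 °C; 8, i-PrMgCl (1.0 equiv), Et2O/toluene, −20 °C; combine, CuI (15 mol %), −20 °C → rt; t-BuOH (1.1 equiv); then CuI (10 mol %), 1,10-phenanthroline, Cs2CO3, toluene, 105 °C (Et2O distilled off), same vessel
Reagents that add atoms: none
Why: Deprotonation gives the chloromagnesium alkoxide of the propargylic alcohol, and monovalent copper then catalyses an alkoxide-directed anti-carbomagnesiation in which the ring A benzyl group is delivered to the proximal alkyne carbon (C3–C4 bond) while magnesium ends on the distal carbon inside a five-membered oxamagnesacycle; tert-butanol protonates the vinyl–magnesium bond and the copper/phenanthroline system then couples the O1 alkoxide with the C8a bromide (O1–C8a bond). The closest known reaction types are the copper-catalysed addition of Grignard reagents to propargylic alkoxides, which gives 2-substituted allylic alcohols, and the intramolecular Ullmann ether synthesis of chromans. Ring C closes in the second event as a six-membered ring by intramolecular aryl C–O coupling, O1 attacking the ipso carbon C8a through an aryl–copper alkoxide (6-exo with respect to the arene). No stereocentre is created: C3 is left sp2 as an exocyclic methylene, and the C2 stereocentre set in step 4 is a spectator because neither C2–H nor the C2–O1 bond is broken (its descriptor changes only through ranking rules). The step needs regioselectivity for C3 over the terminal alkyne carbon, which the O1–Mg chelate secures, and chemoselectivity between the two halides, which is secured because magnesium inserts into the benzylic C–Cl bond at 0 °C whereas copper reaches the aryl C–Br bond only at 105 °C; both ortho positions of the benzyl Grignard reagent are substituted, so ortho transfer cannot occur. With only one hydroxyl in the substrate no other ring size can form, and quenching the vinylmagnesium bond before heating removes the competing C-arylation.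

Step 6
Reactants: 13 (2S)-5,7-bis(benzyloxy)-3-methylidene-2-[3,4,5-tris(benzyloxy)phenyl]chromane
Product: 14 (2R)-5,7-bis(benzyloxy)-2-[3,4,5-tris(benzyloxy)phenyl]chroman-3-one
Conditions: OsO4 (2 mol %), NaIO4, 2,6-lutidine, dioxane/H2O, rt; crude product used at once
Reagents that add atoms: sodium periodate, [Na+].[O-]I(=O)(=O)=O (terminal oxidant; the oxygen is relayed through OsO4)
Why: Lemieux–Johnson oxidation (dihydroxylation of the unhindered 1,1-disubstituted alkene, then periodate cleavage) excises the surplus carbon as formaldehyde and unveils the C3 ketone under buffered conditions, so that the adjacent benzylic C2 stereocentre should not be enolised.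

Step 7
Reactants: 14 (2R)-5,7-bis(benzyloxy)-2-[3,4,5-tris(benzyloxy)phenyl]chroman-3-one
Product: 15 (2R,3R)-5,7-bis(benzyloxy)-2-[3,4,5-tris(benzyloxy)phenyl]chroman-3-ol (penta-O-benzyl-epigallocatechin)
Conditions: Li[HB(s-Bu)3], LiBr, THF, −78 °C
Reagents that add atoms: none
Why: Reduction of the flavan-3-one with the bulky hydride Li[HB(s-Bu)3] should deliver hydride to C3 from the face opposite the C2 aryl group, so that the new 3-OH is cis to the aryl group (3R), the established way from flavan-3-ones into the epi series.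

Step 8
Reactants: 15 penta-O-benzyl-epigallocatechin
Product: 16 4β-(2-ethoxyethoxy)-penta-O-benzyl-epigallocatechin (ether oxygen on C4 trans to the 3-OH)
Conditions: DDQ, 2-ethoxyethanol, CH2Cl2, rt
Reagents that add atoms: 2-ethoxyethanol, CCOCCO
Why: DDQ abstracts hydride from the C4–H bond, which is activated by the ortho and para oxygens of ring A, and 2-ethoxyethanol traps the resulting quinone methide-type cation trans to the 3-OH in a benzylic oxidative etherification; the less electron-rich C2–H is not attacked.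

Step 9
Reactants: 17 (+)-gallocatechin
Product: 19 (2R,3S)-3,5,7-tris(benzyloxy)-2-[3,4,5-tris(benzyloxy)phenyl]chromane (hexa-O-benzyl-gallocatechin), via pentabenzyl ether 18 (not isolated)
Conditions: BnBr, K2CO3, DMF, rt; then NaH, 0 °C → rt (same flask)
Reagents that add atoms: benzyl bromide, BrCc1ccccc1
Why: Williamson etherification with K2CO3 benzylates the five phenols without opening the pyran ring, and NaH then benzylates the secondary 3-OH; the two stereocentres of the natural product are untouched.

Step 10
Reactants: 19 hexa-O-benzyl-gallocatechin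
Product: 20 (2R,3S)-3,5,7-tris(benzyloxy)-8-bromo-2-[3,4,5-tris(benzyloxy)phenyl]chromane
Conditions: NBS, CH2Cl2, −20 °C
Reagents that add atoms: N-bromosuccinimide, O=C1CCC(=O)N1Br
Why: Electrophilic aromatic bromination of the phloroglucinol-type ring A should occur at the more accessible C8, which caps this position so that only C6 remains nucleophilic; no stereocentre is affected.

Step 11
Reactants: 16 4β-(2-ethoxyethoxy)-penta-O-benzyl-epigallocatechin, 20 8-bromo-hexa-O-benzyl-gallocatechin
Product: 21 penta-O-benzyl-epigallocatechin-(4β→6)-8-bromo-hexa-O-benzyl-gallocatechin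
Conditions: TMSOTf (0.3 equiv), 20 (3 equiv), CH2Cl2, −78 → −40 °C
Reagents that add atoms: none
Why: TMSOTf ionises the C4 ether to the ring A-stabilised C4 cation, which the only free ring A position (C6) of the C8-capped nucleophile captures in a Friedel–Crafts alkylation; attack on the face opposite the axial 3-OH sets the new C4 stereocentre 3,4-trans (4β), and the excess of 20 outruns self-condensation.

Step 12
Reactants: 21 penta-O-benzyl-epigallocatechin-(4β→6)-8-bromo-hexa-O-benzyl-gallocatechin, 22 3,4,5-tris(benzyloxy)benzoyl chloride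
Product: 23 3-O-[3,4,5-tris(benzyloxy)benzoyl]-penta-O-benzyl-epigallocatechin-(4β→6)-8-bromo-hexa-O-benzyl-gallocatechin
Conditions: 22 (3 equiv), DMAP, Et3N, CH2Cl2, rt → 40 °C
Reagents that add atoms: none
Why: DMAP-catalysed acylation by the acid chloride can only reach the upper 3-OH, the single free hydroxyl (the lower 3-OH is a benzyl ether), and installs the protected gallate without touching any stereocentre.

Step 13
Reactants: 23 fully protected dimer gallate
Product: 24 epigallocatechin 3-O-gallate-(4β→6)-gallocatechin (target)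
Conditions: H2 (1 atm), Pd(OH)2/C, THF/MeOH/H2O, rt
Reagents that add atoms: none
Why: Hydrogenolysis over Pd(OH)2/C cleaves all fourteen benzyl ethers and removes the C8 bromine by hydrodehalogenation, while the ester, the interflavan bond and the five stereocentres are unaffected.

**Compound list**

1 | 1,3-bis(benzyloxy)-5-bromobenzene | Brc1cc(OCc2ccccc2)cc(OCc2ccccc2)c1 | starting material
2 | N-{[2-bromo-4,6-bis(benzyloxy)phenyl]methylidene}-N-methylmethanaminium dichlorophosphate | C[N+](C)=Cc1c(Br)cc(OCc2ccccc2)cc1OCc1ccccc1.[O-]P(=O)(Cl)Cl | intermediate (not isolated)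
3 | 2-bromo-4,6-bis(benzyloxy)benzaldehyde | O=Cc1c(Br)cc(OCc2ccccc2)cc1OCc1ccccc1 | intermediate
4 | [2-bromo-4,6-bis(benzyloxy)phenyl]methanol | OCc1c(Br)cc(OCc2ccccc2)cc1OCc1ccccc1 | intermediate
5 | 1,5-bis(benzyloxy)-3-bromo-2-(chloromethyl)benzene | ClCc1c(Br)cc(OCc2ccccc2)cc1OCc1ccccc1 | intermediate
6 | 3,4,5-tris(benzyloxy)benzaldehyde | O=Cc1cc(OCc2ccccc2)c(OCc2ccccc2)c(OCc2ccccc2)c1 | starting material
7 | (R)-1-[3,4,5-tris(benzyloxy)phenyl]-3-(trimethylsilyl)prop-2-yn-1-ol (same spatial arrangement as 8) | O[C@@H](C#C[Si](C)(C)C)c1cc(OCc2ccccc2)c(OCc2ccccc2)c(OCc2ccccc2)c1 | intermediate (not isolated)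
8 | (S)-1-[3,4,5-tris(benzyloxy)phenyl]prop-2-yn-1-ol | O[C@@H](C#C)c1cc(OCc2ccccc2)c(OCc2ccccc2)c(OCc2ccccc2)c1 | intermediate
9 | [2-bromo-4,6-bis(benzyloxy)benzyl]magnesium chloride | Cl[Mg]Cc1c(Br)cc(OCc2ccccc2)cc1OCc1ccccc1 | intermediate (not isolated)
10 | chloromagnesium (S)-1-[3,4,5-tris(benzyloxy)phenyl]prop-2-yn-1-olate | Cl[Mg]O[C@@H](C#C)c1cc(OCc2ccccc2)c(OCc2ccccc2)c(OCc2ccccc2)c1 | intermediate (not isolated)
11 | cyclic vinylmagnesium alkoxide (five-membered ring Mg–CH=C3–C2–O1; benzyl group on C3) | [Mg]1C=C(Cc2c(Br)cc(OCc3ccccc3)cc2OCc2ccccc2)[C@@H](c2cc(OCc3ccccc3)c(OCc3ccccc3)c(OCc3ccccc3)c2)O1 | intermediate (not isolated)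
12 | (S)-2-{[2-bromo-4,6-bis(benzyloxy)phenyl]methyl}-1-[3,4,5-tris(benzyloxy)phenyl]prop-2-en-1-ol | O[C@@H](C(=C)Cc1c(Br)cc(OCc2ccccc2)cc1OCc1ccccc1)c1cc(OCc2ccccc2)c(OCc2ccccc2)c(OCc2ccccc2)c1 | intermediate (not isolated)
13 | (2S)-5,7-bis(benzyloxy)-3-methylidene-2-[3,4,5-tris(benzyloxy)phenyl]chromane | C=C1Cc2c(OCc3ccccc3)cc(OCc3ccccc3)cc2O[C@@H]1c1cc(OCc2ccccc2)c(OCc2ccccc2)c(OCc2ccccc2)c1 | intermediate
14 | (2R)-5,7-bis(benzyloxy)-2-[3,4,5-tris(benzyloxy)phenyl]chroman-3-one | O=C1Cc2c(OCc3ccccc3)cc(OCc3ccccc3)cc2O[C@@H]1c1cc(OCc2ccccc2)c(OCc2ccccc2)c(OCc2ccccc2)c1 | intermediate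
15 | (2R,3R)-5,7-bis(benzyloxy)-2-[3,4,5-tris(benzyloxy)phenyl]chroman-3-ol (penta-O-benzyl-epigallocatechin) | O[C@@H]1Cc2c(OCc3ccccc3)cc(OCc3ccccc3)cc2O[C@@H]1c1cc(OCc2ccccc2)c(OCc2ccccc2)c(OCc2ccccc2)c1 | intermediate
16 | 4β-(2-ethoxyethoxy)-penta-O-benzyl-epigallocatechin (2,3-cis, 3,4-trans) | O[C@@H]1[C@@H](OCCOCC)c2c(OCc3ccccc3)cc(OCc3ccccc3)cc2O[C@@H]1c1cc(OCc2ccccc2)c(OCc2ccccc2)c(OCc2ccccc2)c1 | intermediate
17 | (+)-gallocatechin, (2R,3S) | c1c(O)cc2c(c1O)C[C@H](O)[C@@H](c1cc(O)c(O)c(O)c1)O2 | starting material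
18 | (2R,3S)-5,7-bis(benzyloxy)-2-[3,4,5-tris(benzyloxy)phenyl]chroman-3-ol | c1c(OCc3ccccc3)cc2c(c1OCc1ccccc1)C[C@H](O)[C@@H](c1cc(OCc3ccccc3)c(OCc3ccccc3)c(OCc3ccccc3)c1)O2 | intermediate (not isolated)
19 | (2R,3S)-3,5,7-tris(benzyloxy)-2-[3,4,5-tris(benzyloxy)phenyl]chromane | c1c(OCc3ccccc3)cc2c(c1OCc1ccccc1)C[C@H](OCc1ccccc1)[C@@H](c1cc(OCc3ccccc3)c(OCc3ccccc3)c(OCc3ccccc3)c1)O2 | intermediate
20 | (2R,3S)-3,5,7-tris(benzyloxy)-8-bromo-2-[3,4,5-tris(benzyloxy)phenyl]chromane | c1c(OCc3ccccc3)c(Br)c2c(c1OCc1ccccc1)C[C@H](OCc1ccccc1)[C@@H](c1cc(OCc3ccccc3)c(OCc3ccccc3)c(OCc3ccccc3)c1)O2 | intermediate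
21 | penta-O-benzyl-epigallocatechin-(4β→6)-8-bromo-hexa-O-benzyl-gallocatechin (upper 3-OH free) | O[C@@H]1[C@@H](c2c(OCc4ccccc4)c(Br)c3c(c2OCc2ccccc2)C[C@H](OCc2ccccc2)[C@@H](c2cc(OCc4ccccc4)c(OCc4ccccc4)c(OCc4ccccc4)c2)O3)c2c(OCc3ccccc3)cc(OCc3ccccc3)cc2O[C@@H]1c1cc(OCc2ccccc2)c(OCc2ccccc2)c(OCc2ccccc2)c1 | intermediate
22 | 3,4,5-tris(benzyloxy)benzoyl chloride | O=C(Cl)c1cc(OCc2ccccc2)c(OCc2ccccc2)c(OCc2ccccc2)c1 | starting material
23 | 3-O-[3,4,5-tris(benzyloxy)benzoyl]-penta-O-benzyl-epigallocatechin-(4β→6)-8-bromo-hexa-O-benzyl-gallocatechin | O=C(O[C@@H]1[C@@H](c2c(OCc4ccccc4)c(Br)c3c(c2OCc2ccccc2)C[C@H](OCc2ccccc2)[C@@H](c2cc(OCc4ccccc4)c(OCc4ccccc4)c(OCc4ccccc4)c2)O3)c2c(OCc3ccccc3)cc(OCc3ccccc3)cc2O[C@@H]1c1cc(OCc2ccccc2)c(OCc2ccccc2)c(OCc2ccccc2)c1)c1cc(OCc2ccccc2)c(OCc2ccccc2)c(OCc2ccccc2)c1 | intermediate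
24 | epigallocatechin 3-O-gallate-(4β→6)-gallocatechin | O=C(O[C@@H]1[C@@H](c2c(O)cc3c(c2O)C[C@H](O)[C@@H](c2cc(O)c(O)c(O)c2)O3)c2c(O)cc(O)cc2O[C@@H]1c1cc(O)c(O)c(O)c1)c1cc(O)c(O)c(O)c1 | target

**Summary and risks**

Total step count: 13. Longest linear sequence: 10 steps (1, 2, 3, 5, 6, 7, 8, 11, 12, 13).

Steps most likely to fail:

Step 5. The benzylic Grignard reagent may be lost to Wurtz coupling, the carbomagnesiation of the hindered secondary alkoxide may stall (for example through deprotonation of the terminal alkyne), or the allylic alkoxide may isomerise to a ketone during the hot copper stage. The fallback keeps the same two bonds in one flask but reverses the polarity at C3. It sets out from 8, which copper-catalysed α-selective protoboration (B2pin2, CuCl with an N-heterocyclic carbene ligand, NaOt-Bu, MeOH) converts into the internal alkenylboronate (S)-2-(4,4,5,5-tetramethyl-1,3,2-dioxaborolan-2-yl)-1-[3,4,5-tris(benzyloxy)phenyl]prop-2-en-1-ol F1. Suzuki–Miyaura coupling of F1 with the benzylic chloride 5 (Pd(PPh3)4, K3PO4, THF/H2O, 50 °C) forms C3–C4 and gives 12. After exchange of the solvent for toluene, CuI, 1,10-phenanthroline and Cs2CO3 at 105 °C close O1–C8a in the same flask, so that the sequence comes back to the route at 13.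

Step 6. The α-aryl ketone may epimerise at C2 while it is unmasked or handled, so that the configuration set in step 4 erodes. The fallback no longer relies on that configuration. It sets out from 14 of whatever enantiomeric purity and replaces the hydride reduction by a ruthenium diphosphine–diamine hydrogenation with dynamic kinetic resolution (RuCl2[(R)-Xyl-SDP][(S,S)-DPEN] or its mirror image, KOt-Bu, i-PrOH, H2). This racemises C2 through the enolate, reduces one enantiomer to the cis alcohol, and comes back to the route at 15; no new compound is made.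

Step 11. Attack at the hindered C6 position may be slow, so that the C4 cation is consumed by self-condensation of the electrophile or the acid scrambles the new interflavan bond. The fallback changes the electrophile and its mode of activation. It sets out from 16, which BF3·OEt2 and phenylmethanethiol convert into 4β-(benzylthio)-penta-O-benzyl-epigallocatechin F2. F2 is then activated under non-acidic, thiophilic conditions (AgBF4, THF, 0 °C) in the presence of 20 and comes back to the route at 21.

Further compounds
F1 | step 5 | (S)-2-(4,4,5,5-tetramethyl-1,3,2-dioxaborolan-2-yl)-1-[3,4,5-tris(benzyloxy)phenyl]prop-2-en-1-ol | O[C@@H](C(=C)B1OC(C)(C)C(C)(C)O1)c1cc(OCc2ccccc2)c(OCc2ccccc2)c(OCc2ccccc2)c1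
F0 | step 6 | none | none
F2 | step 11 | 4β-(benzylthio)-penta-O-benzyl-epigallocatechin | O[C@@H]1[C@@H](SCc2ccccc2)c2c(OCc3ccccc3)cc(OCc3ccccc3)cc2O[C@@H]1c1cc(OCc2ccccc2)c(OCc2ccccc2)c(OCc2ccccc2)c1
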